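**Retrosynthetic overview**

- Numbering: ring A is the 1,3,5-trisubstituted ring (OH at C1, chain at C3, ether O at C5). Ring B is the hydroquinone ring (ether O at C1', OH at C3' and C6', chain at C5'). Chain carbons C1–C14 are counted from ring A. The target has no stereocentre.
- Feature: the fourteen CH2 groups that bridge C3 of ring A and C5' of ring B carry no functionality, so chain C5–C8 can be carried as a buta-1,3-diyne. The 21-membered ring is then cut at C6–C7 into two terminal alkynes (Eglinton coupling); hydrogenation and O-demethylation follow.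
- The open diyne is a diaryl ether with a hex-5-ynyl arm on ring A and an oct-7-ynyl arm on ring B. Both arms come from B-alkyl Suzuki couplings of TIPS-capped enynes, and the C5(ring A)–O bond from a Chan–Lam coupling.
- The ring B phenol comes from 2-hydroxy-5-methoxybenzaldehyde by bromination, methylation and Baeyer–Villiger oxidation.
- Ring order: both benzene rings are purchased; the macrocycle is the only ring formed (step 10).

Key step: step 10

**Route**

Step 1
Reactants: 1 2-hydroxy-5-methoxybenzaldehyde
Product: 2 3-bromo-2-hydroxy-5-methoxybenzaldehyde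
Conditions: Br2 (1.05 equiv), NaOAc, AcOH, rt
Reagents that add atoms: bromine, BrBr
Why: Electrophilic aromatic bromination is directed by the free phenol to its only open ortho position (C3), because the para position carries OMe and the other ortho position the formyl group.

Step 2
Reactants: 2 3-bromo-2-hydroxy-5-methoxybenzaldehyde
Product: 3 3-bromo-2,5-dimethoxybenzaldehyde
Conditions: MeI, K2CO3, DMF, rt
Reagents that add atoms: iodomethane, CI
Why: Williamson O-methylation of the acidic ortho-formyl phenoxide is a simple SN2 reaction with no competing nucleophile.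

Step 3
Reactants: 3 3-bromo-2,5-dimethoxybenzaldehyde
Product: 5 3-bromo-2,5-dimethoxyphenol, via aryl formate 4 (not isolated)
Conditions: mCPBA, CH2Cl2, 0 °C to rt; NaHCO3 wash; then K2CO3 (cat.), MeOH, rt
Reagents that add atoms: mCPBA, OOC(=O)c1cccc(Cl)c1
Why: Baeyer–Villiger (Dakin-type) oxidation, in which the electron-rich dimethoxyaryl group migrates to oxygen in the Criegee adduct to give the aryl formate, which methanolysis converts into the phenol.

Step 4
Reactants: 6 oct-1-en-7-yne
Product: 8 triisopropyl(oct-7-en-1-yn-1-yl)silane, via lithium acetylide 7 (not isolated)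
Conditions: n-BuLi, THF, −78 °C; then TIPSCl, −78 °C to rt
Reagents that add atoms: triisopropylsilyl chloride, CC(C)[Si](Cl)(C(C)C)C(C)C
Why: Deprotonation of the terminal alkyne and C-silylation of the acetylide give a TIPS cap that should survive hydroboration, aqueous base and the copper/air conditions of the later steps.

Step 5
Reactants: 9 hex-1-en-5-yne
Product: 11 (hex-5-en-1-yn-1-yl)triisopropylsilane, via lithium acetylide 10 (not isolated)
Conditions: n-BuLi, THF, −78 °C; then TIPSCl, −78 °C to rt
Reagents that add atoms: triisopropylsilyl chloride, CC(C)[Si](Cl)(C(C)C)C(C)C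
Why: The same acetylide C-silylation as in step 4 also turns the volatile enyne into an easily handled silane.

Step 6
Reactants: 8 triisopropyl(oct-7-en-1-yn-1-yl)silane; 5 3-bromo-2,5-dimethoxyphenol
Product: 13 2,5-dimethoxy-3-[8-(triisopropylsilyl)oct-7-yn-1-yl]phenol, via B-alkyl-9-BBN adduct 12 (not isolated)
Conditions: 8, 9-BBN (0.5 M in THF), 0 °C to rt; then 5, Pd(OAc)2 (cat.), SPhos, aq. K3PO4 (3.5 equiv), THF, 60 °C
Reagents that add atoms: none
Why: 9-BBN adds anti-Markovnikov to the terminal alkene far faster than to the hindered silylalkyne, and the primary alkylborane then undergoes B-alkyl Suzuki–Miyaura coupling with the aryl bromide, the extra base holding the phenol as its phenoxide while the electron-rich Pd/SPhos catalyst still undergoes oxidative addition.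

Step 7
Reactants: 13 2,5-dimethoxy-3-[8-(triisopropylsilyl)oct-7-yn-1-yl]phenol; 14 3-bromo-5-methoxyphenylboronic acid
Product: 15 1-bromo-3-methoxy-5-{2,5-dimethoxy-3-[8-(triisopropylsilyl)oct-7-yn-1-yl]phenoxy}benzene
Conditions: 14 (2.5 equiv), Cu(OAc)2 (2 equiv), pyridine (5 equiv), 4 Å molecular sieves, CH2Cl2, dry air, rt
Reagents that add atoms: none
Why: Chan–Lam oxidative O-arylation, in which the arylboronic acid transmetalates to divalent copper and the aryl–O bond forms by reductive elimination at room temperature, leaving the aryl bromide and the silyl-capped alkyne (which cannot undergo Glaser coupling) untouched.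

Step 8
Reactants: 11 (hex-5-en-1-yn-1-yl)triisopropylsilane; 15 1-bromo-3-methoxy-5-{2,5-dimethoxy-3-[8-(triisopropylsilyl)oct-7-yn-1-yl]phenoxy}benzene
Product: 17 1-methoxy-3-[6-(triisopropylsilyl)hex-5-yn-1-yl]-5-{2,5-dimethoxy-3-[8-(triisopropylsilyl)oct-7-yn-1-yl]phenoxy}benzene, via B-alkyl-9-BBN adduct 16 (not isolated)
Conditions: 11, 9-BBN (0.5 M in THF), 0 °C to rt; then 15, PdCl2(dppf) (cat.), aq. K3PO4, THF/DMF, 60 °C
Reagents that add atoms: none
Why: Chemoselective hydroboration of the terminal alkene followed by B-alkyl Suzuki–Miyaura coupling at the only aryl bromide installs the ring A arm, and the diaryl ether, methyl ethers and both TIPS-alkynes are inert to these conditions.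

Step 9
Reactants: 17 1-methoxy-3-[6-(triisopropylsilyl)hex-5-yn-1-yl]-5-{2,5-dimethoxy-3-[8-(triisopropylsilyl)oct-7-yn-1-yl]phenoxy}benzene
Product: 18 1-(hex-5-yn-1-yl)-3-methoxy-5-[2,5-dimethoxy-3-(oct-7-yn-1-yl)phenoxy]benzene
Conditions: TBAF (1 M in THF, 2.5 equiv), THF, 0 °C to rt
Reagents that add atoms: none
Why: Fluoride-induced cleavage of both alkynyl C–Si bonds (protodesilylation) frees the two terminal alkynes and touches nothing else in the molecule.

Step 10
Reactants: 18 1-(hex-5-yn-1-yl)-3-methoxy-5-[2,5-dimethoxy-3-(oct-7-yn-1-yl)phenoxy]benzene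
Product: 19 21-membered macrocyclic 1,3-diyne (tri-O-methyl ether of the target with C≡C–C≡C at chain C5–C8)
Conditions: Cu(OAc)2 (anhydrous, 10 equiv), pyridine, 60 °C, argon; 18 added by syringe pump over about 12 h to a final concentration near 1 mM
Reagents that add atoms: none
Why: Pyridine and acetate deprotonate each copper-complexed terminal alkyne to a copper acetylide, and oxidation by divalent copper then joins the two alkynyl carbons (chain C6 and C7) with release of monovalent copper, so that two nucleophilic carbons are united at the cost of two equivalents of Cu(OAc)2. The closest known reaction type is the Eglinton (Glaser-type) oxidative coupling of α,ω-diynes to macrocyclic 1,3-diynes. The 21-membered ring closes by end-to-end coupling of the two tethered acetylides, the linear six-atom C4–C9 segment being spanned without strain by the other fifteen ring atoms while the bent meta,meta'-diaryl ether hinge turns both arms to the same side. No stereocentre is formed. The only selectivity needed is ring closure over intermolecular coupling to cyclic dimer and oligomers, and it is secured by slow addition of 18 into a large excess of Cu(OAc)2, which keeps the stationary concentration of uncoupled diyne very low, whereas regiochemistry is no issue because both termini are terminal alkynes and can give only one 1,3-diyne. The aryl methyl ethers and the diaryl ether are inert to Cu(OAc)2 in pyridine.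

Step 11
Reactants: 19 21-membered macrocyclic 1,3-diyne
Product: 20 tri-O-methyl ether of the target (saturated 21-membered diaryl ether macrocycle)
Conditions: H2 (1 atm), 10% Pd/C, EtOAc, rt
Reagents that add atoms: none
Why: Heterogeneous catalytic hydrogenation should saturate the conjugated diyne to four methylene groups, while aryl methyl ethers and the diaryl ether are not hydrogenolysed under these conditions.

Step 12
Reactants: 20 tri-O-methyl ether of the target
Product: 21 CNP0393720.0 (target)
Conditions: BBr3 (6 equiv), CH2Cl2, −78 °C to rt, argon; then degassed H2O, wash with aq. Na2S2O4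
Reagents that add atoms: none
Why: Lewis-acid O-demethylation, in which BBr3 complexes each methoxy oxygen and bromide attacks the methyl group, should cleave all three methyl ethers but not the diaryl ether, which offers no carbon open to SN2 attack; oxygen-free work-up protects the hydroquinone ring B.

**Compound list**

1 | 2-hydroxy-5-methoxybenzaldehyde | COc1ccc(O)c(C=O)c1 | starting material
2 | 3-bromo-2-hydroxy-5-methoxybenzaldehyde | COc1cc(Br)c(O)c(C=O)c1 | intermediate
3 | 3-bromo-2,5-dimethoxybenzaldehyde | COc1cc(Br)c(OC)c(C=O)c1 | intermediate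
4 | 3-bromo-2,5-dimethoxyphenyl formate (not isolated) | COc1cc(Br)c(OC)c(OC=O)c1 | intermediate
5 | 3-bromo-2,5-dimethoxyphenol | COc1cc(Br)c(OC)c(O)c1 | intermediate
6 | oct-1-en-7-yne | C=CCCCCC#C | starting material
7 | lithium oct-7-en-1-yn-1-ide (not isolated) | [Li]C#CCCCCC=C | intermediate
8 | triisopropyl(oct-7-en-1-yn-1-yl)silane | C=CCCCCC#C[Si](C(C)C)(C(C)C)C(C)C | intermediate
9 | hex-1-en-5-yne | C=CCCC#C | starting material
10 | lithium hex-5-en-1-yn-1-ide (not isolated) | [Li]C#CCCC=C | intermediate
11 | (hex-5-en-1-yn-1-yl)triisopropylsilane | C=CCCC#C[Si](C(C)C)(C(C)C)C(C)C | intermediate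
12 | 9-[8-(triisopropylsilyl)oct-7-yn-1-yl]-9-borabicyclo[3.3.1]nonane (not isolated) | CC(C)[Si](C#CCCCCCCB1C2CCCC1CCC2)(C(C)C)C(C)C | intermediate
13 | 2,5-dimethoxy-3-[8-(triisopropylsilyl)oct-7-yn-1-yl]phenol | COc1cc(O)c(OC)c(CCCCCCC#C[Si](C(C)C)(C(C)C)C(C)C)c1 | intermediate
14 | 3-bromo-5-methoxyphenylboronic acid | COc1cc(Br)cc(c1)B(O)O | starting material
15 | 1-bromo-3-methoxy-5-{2,5-dimethoxy-3-[8-(triisopropylsilyl)oct-7-yn-1-yl]phenoxy}benzene | COc1cc(Br)cc(c1)Oc1cc(OC)cc(CCCCCCC#C[Si](C(C)C)(C(C)C)C(C)C)c1OC | intermediate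
16 | 9-[6-(triisopropylsilyl)hex-5-yn-1-yl]-9-borabicyclo[3.3.1]nonane (not isolated) | CC(C)[Si](C#CCCCCB1C2CCCC1CCC2)(C(C)C)C(C)C | intermediate
17 | 1-methoxy-3-[6-(triisopropylsilyl)hex-5-yn-1-yl]-5-{2,5-dimethoxy-3-[8-(triisopropylsilyl)oct-7-yn-1-yl]phenoxy}benzene | COc1cc(CCCCC#C[Si](C(C)C)(C(C)C)C(C)C)cc(c1)Oc1cc(OC)cc(CCCCCCC#C[Si](C(C)C)(C(C)C)C(C)C)c1OC | intermediate
18 | 1-(hex-5-yn-1-yl)-3-methoxy-5-[2,5-dimethoxy-3-(oct-7-yn-1-yl)phenoxy]benzene | COc1cc(CCCCC#C)cc(c1)Oc1cc(OC)cc(CCCCCCC#C)c1OC | intermediate
19 | 21-membered macrocyclic 1,3-diyne, tri-O-methyl ether of the target with the diyne at chain C5–C8 | COc1cc2cc(c1)Oc1cc(OC)cc(c1OC)CCCCCCC#CC#CCCCC2 | intermediate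
20 | tri-O-methyl ether of the target, saturated macrocycle | COc1cc2cc(c1)Oc1cc(OC)cc(c1OC)CCCCCCCCCCCCCC2 | intermediate
21 | CNP0393720.0 | Oc1cc2cc(c1)Oc1cc(O)cc(c1O)CCCCCCCCCCCCCC2 | target

**Step count**

Total: 12 steps. Longest linear sequence: 10 steps (1 to 21 through steps 1, 2, 3, 6, 7, 8, 9, 10, 11, 12); steps 4 and 5 are side branches.

**Steps most likely to fail**

Step 10. Intermolecular oxidative coupling may outrun ring closure, so that cyclic dimer and linear oligomers form in place of the 21-membered ring. The fallback forms the same C6–C7 bond by an intramolecular Cadiot–Chodkiewicz coupling of a bromoalkyne with a terminal alkyne, which needs no stoichiometric oxidant. It sets out from 15 and 9. Lithiation of 9 (through 10) and quenching with TMSCl should give (hex-5-en-1-yn-1-yl)trimethylsilane F1. Hydroboration of F1 with 9-BBN should give the B-alkyl-9-BBN adduct F2 (not isolated), which is coupled with 15 (PdCl2(dppf), anhydrous K3PO4, DMF/THF, 60 °C) to the mixed TMS/TIPS bis-silyl diaryl ether F3. NBS with AgNO3 (cat.) in acetone at rt should exchange only the C–SiMe3 group for bromine and give the bromoalkyne with the TIPS group intact, F4. TBAF buffered with AcOH in THF at 0 °C then removes the TIPS group to give the ω-bromoalkyne/terminal alkyne F5. Slow addition of F5 to CuCl (cat.), NH2OH·HCl and n-BuNH2 in THF/MeOH at rt should close the ring to 19, where the route resumes at step 11.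

Step 7. The ortho-methoxy phenol may be arylated slowly, while the boronic acid is lost to protodeboronation, oxidation to the phenol or homocoupling. The fallback is an Ullmann-type ether synthesis that sets out from 13. It uses commercial 1-bromo-3-iodo-5-methoxybenzene (COc1cc(Br)cc(I)c1) with CuI (cat.), picolinic acid and K3PO4 in DMSO at 80 °C. The C–I bond should react selectively over the C–Br bond and give 15 directly, where the route resumes at step 8. This fallback makes no new compound (F0).

Step 6. Oxidative addition to the electron-rich bromophenoxide may be slow, so that the alkylborane is lost to protodeboronation or β-hydride elimination before coupling. The fallback moves the coupling to the aldehyde stage and sets out from 3 and 12. Coupling of 3 with 12 (PdCl2(dppf), aq. K3PO4, THF/DMF, 60 °C) should give 2,5-dimethoxy-3-[8-(triisopropylsilyl)oct-7-yn-1-yl]benzaldehyde F6. Baeyer–Villiger oxidation of F6 with mCPBA in CH2Cl2 should give the aryl formate F7 (not isolated), which K2CO3 (cat.) in MeOH cleaves to 13, where the route resumes at step 7.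

**Further compounds**

F1 | step 10 | (hex-5-en-1-yn-1-yl)trimethylsilane | C=CCCC#C[Si](C)(C)C
F2 | step 10 | 9-[6-(trimethylsilyl)hex-5-yn-1-yl]-9-borabicyclo[3.3.1]nonane (not isolated) | C[Si](C)(C)C#CCCCCB1C2CCCC1CCC2
F3 | step 10 | 1-methoxy-3-[6-(trimethylsilyl)hex-5-yn-1-yl]-5-{2,5-dimethoxy-3-[8-(triisopropylsilyl)oct-7-yn-1-yl]phenoxy}benzene | COc1cc(CCCCC#C[Si](C)(C)C)cc(c1)Oc1cc(OC)cc(CCCCCCC#C[Si](C(C)C)(C(C)C)C(C)C)c1OC
F4 | step 10 | 1-(6-bromohex-5-yn-1-yl)-3-methoxy-5-{2,5-dimethoxy-3-[8-(triisopropylsilyl)oct-7-yn-1-yl]phenoxy}benzene | COc1cc(CCCCC#CBr)cc(c1)Oc1cc(OC)cc(CCCCCCC#C[Si](C(C)C)(C(C)C)C(C)C)c1OC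
F5 | step 10 | 1-(6-bromohex-5-yn-1-yl)-3-methoxy-5-[2,5-dimethoxy-3-(oct-7-yn-1-yl)phenoxy]benzene | COc1cc(CCCCC#CBr)cc(c1)Oc1cc(OC)cc(CCCCCCC#C)c1OC
F0 | step 7 | none | none
F6 | step 6 | 2,5-dimethoxy-3-[8-(triisopropylsilyl)oct-7-yn-1-yl]benzaldehyde | COc1cc(C=O)c(OC)c(CCCCCCC#C[Si](C(C)C)(C(C)C)C(C)C)c1
F7 | step 6 | 2,5-dimethoxy-3-[8-(triisopropylsilyl)oct-7-yn-1-yl]phenyl formate (not isolated) | COc1cc(OC=O)c(OC)c(CCCCCCC#C[Si](C(C)C)(C(C)C)C(C)C)c1
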